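**Plan**

- Retrosynthesis: the C3–C4 oxirane oxygen is removed first. The 14-membered ring is then cut at C9–C10 (Pd allylic alkylation by a C10 bis-sulfonyl carbanion). The chain is cut further at C10–C11 (Mitsunobu), C12–C13 (aldol), C1–C15 together with the lactone C–O (epoxide opening and lactonisation), C1–C2 (Cu allyl–alkynyl coupling) and C7–C8 (Baylis–Hillman).
- Enabling feature: C7–C8(=C19H2)–C9 is a 2-substituted allyl unit, the pattern of a reduced Baylis–Hillman adduct, and its two CH2 termini are equivalent. It is followed by the plain C9–C11 methylenes, so C10 can carry two removable sulfones as the nucleophile.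
- Forward order: geraniol gives C2–C7 with the 3E alkene; the acrylate adds C8, C9 and C19; propargyl alcohol adds C13, C14 and C1; ethoxyacetylene adds C15 and C16 and closes the γ-lactone (step 12); the propionyl unit adds C11, C12 and C20; bis(phenylsulfonyl)methane adds C10. The carbocycle closes in step 21 and the oxirane forms last (step 26).
- Stereochemistry: C7 comes from the β-isocupreidine Baylis–Hillman reaction; C14 and C1 from Sharpless epoxidation (L-tartrate) and invertive epoxide opening; C12 and C13 from the thiazolidinethione auxiliary; C3 and C4 from the Shi ketone; the alkene geometry from geraniol.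

Key step: step 21

Remark: cembrane numbering (C1–C20, as in the plan) is used for all intermediates. The target SMILES is read as 1S,3R,4R,7R,12S,13R,14R, with a cis-fused lactone and an oxirane derived from the 3E alkene. TBS = tert-butyldimethylsilyl, PMB = 4-methoxybenzyl, HFIP = 1,1,1,3,3,3-hexafluoropropan-2-yl.

**Route**

Step 1
Reactants: 1 geraniol
Product: 2 geranyl PMB ether
Conditions: NaH, PMBCl, Bu4NI (cat.), THF/DMF, 0 °C → rt
Reagents that add atoms: 4-methoxybenzyl chloride, COc1ccc(CCl)cc1
Why: Williamson ether synthesis; the PMB ether masks the C2 oxygen through the hydride steps and can later be removed oxidatively beside silyl ethers.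

Step 2
Reactants: 2 geranyl PMB ether
Product: 3 6,7-epoxygeranyl PMB ether (racemic at the oxirane CH)
Conditions: mCPBA (1.05 equiv), NaHCO3, CH2Cl2, −20 → 0 °C
Reagents that add atoms: 3-chloroperbenzoic acid, O=C(OO)c1cccc(Cl)c1
Why: Prilezhaev epoxidation, in which the terminal trisubstituted alkene should react before the 2,3-alkene that is deactivated by the allylic ether oxygen; the new stereocentre is lost in the next step.

Step 3
Reactants: 3 6,7-epoxygeranyl PMB ether
Product: 4 (4E)-6-(PMB-oxy)-4-methylhex-4-enal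
Conditions: H5IO6, THF/Et2O, 0 °C
Reagents that add atoms: none
Why: Periodic acid opens the epoxide and cleaves the resulting glycol (Malaprade-type cleavage), giving the future C7 aldehyde and acetone while the remaining alkene and the PMB ether are inert.

Step 4
Reactants: 4 (4E)-6-(PMB-oxy)-4-methylhex-4-enal; 5 HFIP acrylate
Product: 6 HFIP (3R,6E)-3-hydroxy-8-(PMB-oxy)-6-methyl-2-methylideneoct-6-enoate
Conditions: β-isocupreidine (10 mol %), DMF, −55 °C
Reagents that add atoms: 5 HFIP acrylate, C=CC(=O)OC(C(F)(F)F)C(F)(F)F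
Why: Hatakeyama asymmetric Morita–Baylis–Hillman reaction; the quinuclidine nitrogen adds to the activated acrylate and the phenolic hydroxyl of the catalyst orders the aldol/elimination sequence by hydrogen bonding, so the C7 carbinol should form with R configuration under catalyst control.

Step 5
Reactants: 6 HFIP (3R,6E)-3-hydroxy-8-(PMB-oxy)-6-methyl-2-methylideneoct-6-enoate
Product: 7 (3R,6E)-8-(PMB-oxy)-6-methyl-2-methylideneoct-6-ene-1,3-diol
Conditions: DIBAL-H (4.5 equiv), CH2Cl2, −78 → −20 °C; Rochelle salt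
Reagents that add atoms: none
Why: 1,2-reduction of the acrylate ester by DIBAL-H gives the 2-methylene-1,3-diol (C7 secondary, C9 primary) without touching the PMB ether or C7.

Step 6
Reactants: 7 (3R,6E)-8-(PMB-oxy)-6-methyl-2-methylideneoct-6-ene-1,3-diol
Product: 8 bis-TBS ether of 7 (C7 and C9 silylated)
Conditions: TBSCl, imidazole, DMF, rt
Reagents that add atoms: tert-butyldimethylsilyl chloride, CC(C)(C)[Si](C)(C)Cl
Why: Imidazole-promoted silylation of both hydroxyls gives ethers that withstand hydride, aluminium and titanium reagents and make C7 non-ionisable in the ring closure.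

Step 7
Reactants: 8 bis-TBS ether of 7
Product: 9 (2E,6R)-6-(TBSO)-7-(TBSO-methyl)-3-methylocta-2,7-dien-1-ol
Conditions: DDQ, CH2Cl2/pH 7 buffer, 0 °C
Reagents that add atoms: none
Why: Oxidative PMB cleavage by hydride abstraction at the electron-rich benzylic position and hydrolysis of the oxocarbenium ion leaves both silyl ethers and the alkenes intact.

Step 8
Reactants: 9 (2E,6R)-6-(TBSO)-7-(TBSO-methyl)-3-methylocta-2,7-dien-1-ol
Product: 10 (2E,6R)-1-bromo-6-(TBSO)-7-(TBSO-methyl)-3-methylocta-2,7-diene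
Conditions: CBr4, PPh3, CH2Cl2, 0 °C; used crude
Reagents that add atoms: carbon tetrabromide, BrC(Br)(Br)Br
Why: Appel bromination under neutral conditions converts the primary allylic alcohol to the bromide without allylic transposition or desilylation.

Step 9
Reactants: 10 (2E,6R)-1-bromo-6-(TBSO)-7-(TBSO-methyl)-3-methylocta-2,7-diene; 11 propargyl alcohol
Product: 12 (5E,9R)-9-(TBSO)-10-(TBSO-methyl)-6-methylundeca-5,10-dien-2-yn-1-ol
Conditions: CuI (10 mol %), Bu4NI (10 mol %), K2CO3, DMF, rt
Reagents that add atoms: 11 propargyl alcohol, C#CCO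
Why: Copper-catalysed allyl–alkynyl coupling (Jeffery conditions); the copper acetylide substitutes the primary allylic bromide at its unhindered α-carbon, forming C1–C2 and keeping the 3E alkene.

Step 10
Reactants: 12 (5E,9R)-9-(TBSO)-10-(TBSO-methyl)-6-methylundeca-5,10-dien-2-yn-1-ol
Product: 13 (2E,5E,9R)-9-(TBSO)-10-(TBSO-methyl)-6-methylundeca-2,5,10-trien-1-ol
Conditions: Red-Al, THF, 0 °C → rt
Reagents that add atoms: none
Why: Alkoxide-directed trans-hydroalumination of the propargylic alcohol and protonolysis give the E allylic alcohol (C14=C1) only.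

Step 11
Reactants: 13 (2E,5E,9R)-9-(TBSO)-10-(TBSO-methyl)-6-methylundeca-2,5,10-trien-1-ol
Product: 14 [(2S,3S)-3-{(2E,6R)-6-(TBSO)-7-(TBSO-methyl)-3-methylocta-2,7-dienyl}oxiran-2-yl]methanol
Conditions: Ti(OiPr)4 (10 mol %), L-(+)-diethyl tartrate (12 mol %), t-BuOOH, 4 Å MS, CH2Cl2, −20 °C
Reagents that add atoms: tert-butyl hydroperoxide, CC(C)(C)OO
Why: Sharpless asymmetric epoxidation; only the allylic alcohol binds titanium, and the L-tartrate complex delivers oxygen to the face that gives the 2S,3S epoxy alcohol, which fixes C14 and the configuration at C1 that is inverted next.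

Step 12
Reactants: 14 [(2S,3S)-3-{(2E,6R)-6-(TBSO)-7-(TBSO-methyl)-3-methylocta-2,7-dienyl}oxiran-2-yl]methanol; 15 ethoxyacetylene
Product: 17 cis-(4S,5R)-5-(hydroxymethyl)-4-[(2E,6R)-6-(TBSO)-7-(TBSO-methyl)-3-methylocta-2,7-dienyl]oxolan-2-one, via ynol ether diol 16 (not isolated)
Conditions: 15, n-BuLi, toluene, −78 °C; Et2AlCl, 0 °C; then 14, 0 °C → rt; Rochelle salt; then TsOH·H2O (cat.), wet THF, 0 °C
Reagents that add atoms: 15 ethoxyacetylene, C#COCC; water, O
Why: Alkynylalane opening of a 2,3-epoxy alcohol; the substrate is bound as its aluminium alkoxide and the ethoxyethynyl group attacks C1, the oxirane carbon remote from the CH2O–Al group, with inversion, which turns the trans epoxide into the 1S,14R array of a cis lactone, and mild acid then hydrates the ynol ether through the ketene acetal formed with the C14 hydroxyl, closing the five-membered lactone in preference to the six-membered one.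

Step 13
Reactants: 17 cis-(4S,5R)-5-(hydroxymethyl)-4-[(2E,6R)-6-(TBSO)-7-(TBSO-methyl)-3-methylocta-2,7-dienyl]oxolan-2-one
Product: 18 (2R,3S)-3-[(2E,6R)-6-(TBSO)-7-(TBSO-methyl)-3-methylocta-2,7-dienyl]-5-oxooxolane-2-carbaldehyde
Conditions: Dess–Martin periodinane, NaHCO3, CH2Cl2, 0 °C → rt; used at once
Reagents that add atoms: none
Why: Dess–Martin oxidation under buffered, non-basic conditions gives the C13 aldehyde, which is used directly so that the α-acyloxy centre C14 is not epimerised.

Step 14
Reactants: 19 (R)-4-benzyl-1,3-thiazolidine-2-thione; 20 propanoyl chloride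
Product: 21 (R)-4-benzyl-3-propanoyl-1,3-thiazolidine-2-thione
Conditions: Et3N, DMAP (cat.), CH2Cl2, 0 °C
Reagents that add atoms: 20 propanoyl chloride, CCC(Cl)=O
Why: N-acylation of the thiazolidinethione gives the propionate donor for the aldol reaction.

Step 15
Reactants: 18 (2R,3S)-3-[(2E,6R)-6-(TBSO)-7-(TBSO-methyl)-3-methylocta-2,7-dienyl]-5-oxooxolane-2-carbaldehyde; 21 (R)-4-benzyl-3-propanoyl-1,3-thiazolidine-2-thione
Product: 22 syn-aldol adduct (12R,13R): lactone 18 extended by C13(OH)–C12(Me)–C11(=O)–N-thiazolidinethione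
Conditions: 21, TiCl4, i-Pr2NEt, NMP, CH2Cl2, 0 °C; then 18, −78 → 0 °C
Reagents that add atoms: 21 (R)-4-benzyl-3-propanoyl-1,3-thiazolidine-2-thione, CCC(=O)N1C(=S)SC[C@H]1Cc1ccccc1
Why: Crimmins titanium aldol in the Evans-syn mode; the Z chlorotitanium enolate reacts through a non-chelated Zimmerman–Traxler chair on the face away from the benzyl group, so the R auxiliary should set C12 and C13 syn to each other and syn to C14 under auxiliary control.

Step 16
Reactants: 22 syn-aldol adduct (12R,13R)
Product: 23 C13 TBS ether of 22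
Conditions: TBSOTf, 2,6-lutidine, CH2Cl2, −78 → 0 °C
Reagents that add atoms: tert-butyldimethylsilyl triflate, CC(C)(C)[Si](C)(C)OS(=O)(=O)C(F)(F)F
Why: Silylation of the hindered secondary alcohol with the silyl triflate blocks retro-aldol and translactonisation pathways and installs the C13 ether carried through the ring closure.

Step 17
Reactants: 23 C13 TBS ether of 22
Product: 24 C11 primary alcohol (1S,7R,12S,13R,14R; C7/C9/C13 TBS ethers; saturated lactone)
Conditions: NaBH4, THF/EtOH, 0 °C
Reagents that add atoms: none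
Why: Reductive cleavage of the activated thioimide; the N-acyl thiazolidinethione is far more electrophilic than the γ-lactone, so borohydride at 0 °C should reduce only the exocyclic acyl group to the C11 alcohol and release the auxiliary.

Step 18
Reactants: 24 C11 primary alcohol; 25 bis(phenylsulfonyl)methane
Product: 26 C10 bis(phenylsulfonyl)methyl compound (C7/C9/C13 TBS ethers; saturated lactone)
Conditions: PPh3, DIAD, THF, 0 → 40 °C
Reagents that add atoms: 25 bis(phenylsulfonyl)methane, O=S(=O)(CS(=O)(=O)c1ccccc1)c1ccccc1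
Why: Mitsunobu C-alkylation; the bis-sulfone (pKa about 12) protonates the betaine and its carbanion displaces the alkoxyphosphonium group at the primary C11 carbon, forming C10–C11 without a base that could open the lactone.

Step 19
Reactants: 26 C10 bis(phenylsulfonyl)methyl compound
Product: 27 C9 allylic alcohol (C7/C13 TBS ethers)
Conditions: HF·pyridine, pyridine, THF, 0 °C
Reagents that add atoms: none
Why: Selective silyl ether cleavage; buffered HF·pyridine should remove the unhindered primary allylic TBS ether at C9 well before the two secondary TBS ethers.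

Step 20
Reactants: 27 C9 allylic alcohol
Product: 28 C9 methyl carbonate (open-chain cyclisation precursor; 1S,7R,12S,13R,14R; 3E)
Conditions: ClCO2Me, pyridine, DMAP (cat.), CH2Cl2, 0 °C
Reagents that add atoms: methyl chloroformate, COC(Cl)=O
Why: O-acylation of the primary allylic alcohol with methyl chloroformate; pyridine is too weak a base to deprotonate the bis-sulfone, so only the carbonate forms.

Step 21
Reactants: 28 C9 methyl carbonate
Product: 29 (1S,3E,7R,12S,13R,14R)-7,13-bis(TBSO)-8-methylidene-10,10-bis(phenylsulfonyl)cembr-3-en-16,14-olide (14-membered carbocycle)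
Conditions: Pd2(dba)3·CHCl3 (5 mol %), dppe (12 mol %), THF, 65 °C, syringe-pump addition of 28 (final ca. 1 mM)
Reagents that add atoms: none
Why: Pd(0) ionises the primary allylic methyl carbonate to a 2-substituted π-allylpalladium cation, CO2 is lost, and the freed methoxide deprotonates the C10 bis-sulfone, whose soft carbanion attacks a CH2 terminus of the allyl ligand on the face opposite palladium (Tsuji–Trost allylic alkylation under neutral carbonate conditions). The closest known reaction type is the palladium-catalysed macrocyclisation of tethered bis(sulfonyl) carbanions onto allylic esters. The 14-membered carbocycle closes by C9–C10 bond formation with the allyl double bond left exocyclic (C8=C19), and because both allyl termini are CH2 groups, attack at either gives the same ring. No stereocentre is created and the 3E alkene is not touched. The step needs ionisation at C9 only and cyclisation over oligomerisation: the C7 oxygen is a silyl ether that Pd(0) does not ionise, the lactone is saturated so the carbanion has no Michael acceptor, and slow addition keeps the substrate dilute.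

Step 22
Reactants: 29 macrocyclic bis-sulfone
Product: 30 (1S,3E,7R,12S,13R,14R)-7,13-bis(TBSO)-8-methylidenecembr-3-en-16,14-olide
Conditions: 6 % Na(Hg), Na2HPO4, MeOH/THF, −20 °C
Reagents that add atoms: none
Why: Reductive desulfonylation by electron transfer from sodium amalgam; each C–S bond is cleaved to a carbanion that methanol protonates, the phosphate buffer protects the lactone, and no β-leaving group is present.

Step 23
Reactants: 30 desulfonylated macrocyclic lactone
Product: 33 α-methylene lactone (7,13-bis-TBS ether), via Mannich base 31 (not isolated), via methiodide 32 (not isolated)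
Conditions: LDA, THF, −78 °C; CH2=NMe2+ I−, −78 °C → rt; then MeI, MeOH, rt; then aq. NaHCO3/CH2Cl2
Reagents that add atoms: Eschenmoser's salt, C=[N+](C)C.[I-]
Why: α-Methylenation of the lactone; the lithium enolate at C15 undergoes a Mannich reaction with the iminium salt, and quaternisation followed by mild-base elimination of trimethylamine gives the exocyclic enoate, with C1 and C14 not enolisable.

Step 24
Reactants: 33 α-methylene lactone (7,13-bis-TBS ether)
Product: 34 7,13-diol
Conditions: HF·pyridine, THF, 0 °C → rt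
Reagents that add atoms: none
Why: Fluoride-mediated cleavage of both secondary silyl ethers under mildly acidic conditions avoids conjugate addition to the α-methylene lactone.

Step 25
Reactants: 34 7,13-diol
Product: 35 7,13-diacetate (3E alkene)
Conditions: Ac2O, pyridine, DMAP (cat.), CH2Cl2, rt
Reagents that add atoms: acetic anhydride, CC(=O)OC(C)=O
Why: DMAP-catalysed acetylation of both secondary alcohols.

Step 26
Reactants: 35 7,13-diacetate
Product: 36 target, (1S,3R,4R,7R,12S,13R,14R)-7,13-diacetoxy-3,4-epoxy-cembra-8(19),15(17)-dien-16,14-olide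
Conditions: D-fructose-derived Shi ketone (30 mol %), Oxone, K2CO3, Bu4NHSO4, MeCN/dimethoxymethane, aq. Na2B4O7–EDTA buffer, 0 °C
Reagents that add atoms: Oxone (potassium peroxymonosulfate), [K+].[O-]S(=O)(=O)OO
Why: Shi asymmetric epoxidation; the chiral dioxirane transfers oxygen to the electron-rich trisubstituted C3=C4 alkene through a spiro transition state whose facial preference for E-trisubstituted alkenes corresponds to the 3R,4R oxirane (reagent control), while the 1,1-disubstituted C8=C19 alkene beside the allylic acetate and the electron-poor α-methylene lactone should react much more slowly.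

**Compound list**

1 | geraniol | CC(C)=CCC/C(C)=C/CO | starting material
2 | geranyl PMB ether | CC(C)=CCC/C(C)=C/COCc1ccc(OC)cc1 | intermediate
3 | 6,7-epoxygeranyl PMB ether (racemic oxirane) | CC1(C)OC1CC/C(C)=C/COCc1ccc(OC)cc1 | intermediate
4 | (4E)-6-(PMB-oxy)-4-methylhex-4-enal | O=CCC/C(C)=C/COCc1ccc(OC)cc1 | intermediate
5 | HFIP acrylate | C=CC(=O)OC(C(F)(F)F)C(F)(F)F | starting material
6 | HFIP (3R,6E)-3-hydroxy-8-(PMB-oxy)-6-methyl-2-methylideneoct-6-enoate | C=C(C(=O)OC(C(F)(F)F)C(F)(F)F)[C@H](O)CC/C(C)=C/COCc1ccc(OC)cc1 | intermediate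
7 | (3R,6E)-8-(PMB-oxy)-6-methyl-2-methylideneoct-6-ene-1,3-diol | C=C(CO)[C@H](O)CC/C(C)=C/COCc1ccc(OC)cc1 | intermediate
8 | bis-TBS ether of 7 | C=C(CO[Si](C)(C)C(C)(C)C)[C@H](O[Si](C)(C)C(C)(C)C)CC/C(C)=C/COCc1ccc(OC)cc1 | intermediate
9 | (2E,6R)-6-(TBSO)-7-(TBSO-methyl)-3-methylocta-2,7-dien-1-ol | C=C(CO[Si](C)(C)C(C)(C)C)[C@H](O[Si](C)(C)C(C)(C)C)CC/C(C)=C/CO | intermediate
10 | (2E,6R)-1-bromo-6-(TBSO)-7-(TBSO-methyl)-3-methylocta-2,7-diene | C=C(CO[Si](C)(C)C(C)(C)C)[C@H](O[Si](C)(C)C(C)(C)C)CC/C(C)=C/CBr | intermediate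
11 | propargyl alcohol | C#CCO | starting material
12 | (5E,9R)-9-(TBSO)-10-(TBSO-methyl)-6-methylundeca-5,10-dien-2-yn-1-ol | C=C(CO[Si](C)(C)C(C)(C)C)[C@H](O[Si](C)(C)C(C)(C)C)CC/C(C)=C/CC#CCO | intermediate
13 | (2E,5E,9R)-9-(TBSO)-10-(TBSO-methyl)-6-methylundeca-2,5,10-trien-1-ol | C=C(CO[Si](C)(C)C(C)(C)C)[C@H](O[Si](C)(C)C(C)(C)C)CC/C(C)=C/C/C=C/CO | intermediate
14 | (2S,3S)-epoxy alcohol of 13 | C=C(CO[Si](C)(C)C(C)(C)C)[C@H](O[Si](C)(C)C(C)(C)C)CC/C(C)=C/C[C@@H]1O[C@H]1CO | intermediate
15 | ethoxyacetylene | C#COCC | starting material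
16 | (2R,3S,5E,9R)-3-(ethoxyethynyl)-9-(TBSO)-10-(TBSO-methyl)-6-methylundeca-5,10-diene-1,2-diol | C=C(CO[Si](C)(C)C(C)(C)C)[C@H](O[Si](C)(C)C(C)(C)C)CC/C(C)=C/C[C@@H](C#COCC)[C@@H](O)CO | intermediate
17 | cis-(4S,5R)-5-(hydroxymethyl)-4-[(2E,6R)-6-(TBSO)-7-(TBSO-methyl)-3-methylocta-2,7-dienyl]oxolan-2-one | C=C(CO[Si](C)(C)C(C)(C)C)[C@H](O[Si](C)(C)C(C)(C)C)CC/C(C)=C/C[C@H]1CC(=O)O[C@H]1CO | intermediate
18 | (2R,3S)-3-[(2E,6R)-6-(TBSO)-7-(TBSO-methyl)-3-methylocta-2,7-dienyl]-5-oxooxolane-2-carbaldehyde | C=C(CO[Si](C)(C)C(C)(C)C)[C@H](O[Si](C)(C)C(C)(C)C)CC/C(C)=C/C[C@H]1CC(=O)O[C@H]1C=O | intermediate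
19 | (R)-4-benzyl-1,3-thiazolidine-2-thione | S=C1N[C@H](Cc2ccccc2)CS1 | starting material
20 | propanoyl chloride | CCC(Cl)=O | starting material
21 | (R)-4-benzyl-3-propanoyl-1,3-thiazolidine-2-thione | CCC(=O)N1C(=S)SC[C@H]1Cc1ccccc1 | intermediate
22 | syn-aldol adduct (12R,13R), free C13–OH | C=C(CO[Si](C)(C)C(C)(C)C)[C@H](O[Si](C)(C)C(C)(C)C)CC/C(C)=C/C[C@H]1CC(=O)O[C@H]1[C@H](O)[C@@H](C)C(=O)N1C(=S)SC[C@H]1Cc1ccccc1 | intermediate
23 | C13 TBS ether of 22 | C=C(CO[Si](C)(C)C(C)(C)C)[C@H](O[Si](C)(C)C(C)(C)C)CC/C(C)=C/C[C@H]1CC(=O)O[C@H]1[C@H](O[Si](C)(C)C(C)(C)C)[C@@H](C)C(=O)N1C(=S)SC[C@H]1Cc1ccccc1 | intermediate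
24 | C11 primary alcohol (1S,7R,12S,13R,14R) | C=C(CO[Si](C)(C)C(C)(C)C)[C@H](O[Si](C)(C)C(C)(C)C)CC/C(C)=C/C[C@H]1CC(=O)O[C@H]1[C@H](O[Si](C)(C)C(C)(C)C)[C@@H](C)CO | intermediate
25 | bis(phenylsulfonyl)methane | O=S(=O)(CS(=O)(=O)c1ccccc1)c1ccccc1 | starting material
26 | C10 bis(phenylsulfonyl)methyl compound, C7/C9/C13 TBS ethers | C=C(CO[Si](C)(C)C(C)(C)C)[C@H](O[Si](C)(C)C(C)(C)C)CC/C(C)=C/C[C@H]1CC(=O)O[C@H]1[C@H](O[Si](C)(C)C(C)(C)C)[C@@H](C)CC(S(=O)(=O)c1ccccc1)S(=O)(=O)c1ccccc1 | intermediate
27 | C9 allylic alcohol, C7/C13 TBS ethers | C=C(CO)[C@H](O[Si](C)(C)C(C)(C)C)CC/C(C)=C/C[C@H]1CC(=O)O[C@H]1[C@H](O[Si](C)(C)C(C)(C)C)[C@@H](C)CC(S(=O)(=O)c1ccccc1)S(=O)(=O)c1ccccc1 | intermediate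
28 | C9 methyl carbonate (cyclisation precursor) | C=C(COC(=O)OC)[C@H](O[Si](C)(C)C(C)(C)C)CC/C(C)=C/C[C@H]1CC(=O)O[C@H]1[C@H](O[Si](C)(C)C(C)(C)C)[C@@H](C)CC(S(=O)(=O)c1ccccc1)S(=O)(=O)c1ccccc1 | intermediate
29 | macrocyclic 10,10-bis(phenylsulfonyl) lactone | C=C1CC(S(=O)(=O)c2ccccc2)(S(=O)(=O)c2ccccc2)C[C@H](C)[C@@H](O[Si](C)(C)C(C)(C)C)[C@@H]2OC(=O)C[C@@H]2C/C=C(\C)CC[C@H]1O[Si](C)(C)C(C)(C)C | intermediate
30 | desulfonylated macrocyclic lactone | C=C1CCC[C@H](C)[C@@H](O[Si](C)(C)C(C)(C)C)[C@@H]2OC(=O)C[C@@H]2C/C=C(\C)CC[C@H]1O[Si](C)(C)C(C)(C)C | intermediate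
31 | C15 (dimethylaminomethyl) lactone (C15 configuration undefined) | C=C1CCC[C@H](C)[C@@H](O[Si](C)(C)C(C)(C)C)[C@@H]2OC(=O)C(CN(C)C)[C@@H]2C/C=C(\C)CC[C@H]1O[Si](C)(C)C(C)(C)C | intermediate
32 | trimethylammonium iodide of 31 | C=C1CCC[C@H](C)[C@@H](O[Si](C)(C)C(C)(C)C)[C@@H]2OC(=O)C(C[N+](C)(C)C)[C@@H]2C/C=C(\C)CC[C@H]1O[Si](C)(C)C(C)(C)C.[I-] | intermediate
33 | α-methylene lactone, 7,13-bis-TBS ether | C=C1CCC[C@H](C)[C@@H](O[Si](C)(C)C(C)(C)C)[C@@H]2OC(=O)C(=C)[C@@H]2C/C=C(\C)CC[C@H]1O[Si](C)(C)C(C)(C)C | intermediate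
34 | 7,13-diol | C=C1CCC[C@H](C)[C@@H](O)[C@@H]2OC(=O)C(=C)[C@@H]2C/C=C(\C)CC[C@H]1O | intermediate
35 | 7,13-diacetate (3E alkene) | C=C1CCC[C@H](C)[C@@H](OC(C)=O)[C@@H]2OC(=O)C(=C)[C@@H]2C/C=C(\C)CC[C@H]1OC(C)=O | intermediate
36 | CNP0323853.1 | C=C1CCC[C@H](C)[C@@H](OC(C)=O)[C@@H]2OC(=O)C(=C)[C@@H]2C[C@H]2O[C@]2(C)CC[C@H]1OC(C)=O | target

**Step count and risks**

Total step count: 26. Longest linear sequence: 25 steps (steps 1–13 and 15–26, from geraniol); step 14 prepares the auxiliary reagent.

Steps most likely to fail: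

1. Step 21 (ring closure). Intermolecular allylation may outrun the 14-membered closure and give oligomers. Attack of the hindered tertiary carbanion may also be slow enough for the π-allyl complex to decay by β-hydride loss. Fallback: close the same C9–C10 bond without palladium. Alcohol 27 is converted with CBr4/PPh3 into the C9 allylic bromide F1. Slow addition of F1 to Cs2CO3 in DMF then lets the caesium bis-sulfonyl carbanion displace bromide intramolecularly; SN2 and SN2′ attack on this 2-substituted allyl bromide give the same product. The fallback returns to the route at 29.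

2. Step 26 (late epoxidation). The macrocycle may expose the wrong face of C3=C4, so the chiral dioxirane gives poor facial selectivity. Base-promoted loss of acetate or attack on the enoate at pH 10 is a second concern. Fallback: deliver the oxygen from the opposite face by a halohydrin detour. From 35, NBS in aqueous THF forms the bromonium ion on the exposed face and water opens it at the tertiary carbon, giving the (3S,4R)-3-bromo-4-hydroxy compound F2. Cs2CO3 in MeCN then closes the oxirane with inversion at C3, and the fallback rejoins the route at 36.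

3. Step 18 (Mitsunobu C-alkylation). Displacement at the β-branched C11 carbinol by the bulky, weakly nucleophilic carbanion may be slow. The activated alcohol would then be consumed by alkylation of the hydrazide or by elimination. Fallback: classical alkylation of the preformed carbanion. Alcohol 24 is converted with I2, PPh3 and imidazole into the C11 primary iodide F3. Heating F3 with the sodium salt of 25 (NaH, DMF, 60 °C) gives 26, where the route is rejoined.

**Further compounds**

F1 | step 21 | C9 allylic bromide of 27 (C7/C13 TBS ethers; C10 bis-sulfone) | C=C(CBr)[C@H](O[Si](C)(C)C(C)(C)C)CC/C(C)=C/C[C@H]1CC(=O)O[C@H]1[C@H](O[Si](C)(C)C(C)(C)C)[C@@H](C)CC(S(=O)(=O)c1ccccc1)S(=O)(=O)c1ccccc1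
F2 | step 26 | (3S,4R)-3-bromo-4-hydroxy derivative of 35 | C=C1CCC[C@H](C)[C@@H](OC(C)=O)[C@@H]2OC(=O)C(=C)[C@@H]2C[C@H](Br)[C@](C)(O)CC[C@H]1OC(C)=O
F3 | step 18 | C11 primary iodide of 24 | C=C(CO[Si](C)(C)C(C)(C)C)[C@H](O[Si](C)(C)C(C)(C)C)CC/C(C)=C/C[C@H]1CC(=O)O[C@H]1[C@H](O[Si](C)(C)C(C)(C)C)[C@@H](C)CI
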